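## Structural features

The target is a 4→6-linked biflavonoid. An upper 2,3-trans-3,4-trans flavan-3-ol (resorcinol ring A, catechol ring B, pyran ring C) is bonded through C4 to C6L of a lower 2,3-trans-3,4-cis flavan-3,4-diol (benzo ring D, catechol ring E, pyran ring F). Each pyran ring carries three contiguous stereocentres, C2–C3–C4 (2R,3S,4R) and C2L–C3L–C4L (2R,3S,4S); ring D separates the two triads, so neither can control the other. All three substituents of ring C are equatorial, whereas in ring F the 4L-hydroxyl is axial and cis to the equatorial 3L-hydroxyl, the less stable arrangement. Fragile sites are the two catechols (oxidation), the benzylic 4L-hydroxyl para to O7L (ionised by acid, expelled through a quinone methide by base), the benzylic ether bonds O1–C2 and O1L–C2L, and the doubly benzylic C4–H. The real difficulty is to join C4 to one defined position of ring D from one face, and then to build a second, differently configured heterocycle on ring D without a separate enantioselective step for every centre. The key step uses the fact that C2L is a benzylic carbon para to the 4'-oxygen of ring E. Oxidising ring E to its o-quinone makes C2L electrophilic through the tautomeric quinone methide, so the C8aL hydroxyl of ring D can form O1L–C2L, while C3L with its oxygen is C2 of (R)-danshensu. The same relationship holds in the upper unit (C2 para to a ring-B oxygen, C3 equal to C2 of danshensu), and the plan uses it a second time.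

## Logic of the disconnections

25 ⇒ 24. The eight O–Si bonds are cut last. The free 3,4-diol is the most fragile compound of the route, so it is formed only once and only under buffered fluoride. All earlier chemistry then runs on lipophilic material that cannot be oxidised. The forward step must be near neutral and must also clear two hindered secondary silyl ethers.

24 ⇒ 23 ⇒ 22. The C4L–H bond is cut (carbinol back to carbonyl), then three phenolic O–Si bonds. C4L is the only centre that is neither chiral-pool derived nor the more stable epimer, and a carbonyl next to the fixed C3L lets a bulky hydride set it. This removes one stereocentre and returns ring F to the pyranone level. The demand is hydride delivery from the equatorial face, and no free phenol para to the carbonyl (a phenoxide there would switch the ketone off).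

22 ⇒ 19. The O1L–C2L bond is cut, opening ring F. C2L is para to a ring-E oxygen, so in the forward sense it can be made electrophilic by oxidising ring E alone. The cut removes a ring and a stereocentre and leaves an open-chain ketone whose only stereocentre in the side chain is chiral-pool derived. The forward step must oxidise one catechol among five aromatic rings, close through oxygen in a six-membered mode, place the ring-E aryl group trans to O3L and leave C3L untouched.

19 ⇒ 18 ⇒ 17 + 4. Four O–CH2Ph bonds are cut, then the C4L–C4aL aryl–acyl bond. Benzyl on rings D and E is orthogonal to silyl on rings A and B and on both O3 atoms, so hydrogenolysis frees exactly the groups the oxidation needs. The acyl cut divides the molecule at ring D into the complete upper unit and a three-carbon chiral-pool chain. It requires an aryl-metal at C4aL in the presence of silyl and benzyl ethers, and acylation without over-addition or loss of the α-centre.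

17 ⇒ 16 ⇒ 15 ⇒ 14 + 5. The C4aL–Li and C4aL–Br bonds are cut, then the C4–C6L bond. C4 is a 2,4-dioxygenated benzylic carbon and therefore a natural cation, and ring D is a natural nucleophile. The cut reduces the upper unit to a monomeric flavonoid and ring D to a symmetrical arene. The arene must attack anti to the O3 substituent and through its position para to one and ortho to the other benzyloxy group. Bromine is introduced after the coupling, because a brominated arene would be too poor a nucleophile to outrun ring A of a second molecule.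

14 ⇒ 13 ⇒ 12. The C4–H bond and three phenolic O–Si bonds are cut. The configuration at C4 of 14 is irrelevant because it is erased on ionisation; the step only has to spare the silyl ether para to the carbonyl.

12 ⇒ 9. The O1–C2 bond is cut in the same way as O1L–C2L. The upper unit then comes from the same chiral-pool amide and the same reaction type as the lower one, and the ring closure is first run on a small substrate. The demands are those of the key step.

9 ⇒ 8 ⇒ 7 + 4, and 7 ⇒ 6 ⇒ 5. Four O–CH2Ph bonds, the C4–C4a aryl–acyl bond and a C–Br bond are cut. Rings A and D thus come from the same arene 5, and both three-carbon chains from 4.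

4 ⇒ 3 ⇒ 2 ⇒ 1. The amide C–N bond, the O–Si bond and three O–CH2Ph bonds are cut. The carboxyl carbon becomes C4 and C4L, the carbinol carbon becomes C3 and C3L with its oxygen already in place, and the methylene becomes C2 and C2L. The silyl ether on the carbinol oxygen survives every later step up to the last and serves as the O3 and O3L protecting group of both units.

## Other disconnections considered

Alternative 1: Ring C is cut at O1–C8a at the lactone level. m-Chloroperbenzoic acid would insert oxygen between the carbonyl carbon and the ring-A carbon of the (3S)-3-aryl-6-silyloxyindan-1-one A1 (Baeyer–Villiger oxidation) and give the (4S)-4-aryl-3,4-dihydrocoumarin A2, in which C4 already carries brominated ring D.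
- In favour: the diaryl-methine centre, the one that is hardest to correct later, is fixed first in a small, robust compound; aryl migration proceeds with retention and normally ahead of a primary alkyl group; the reaction type is fully established.
- Against it here: the silyloxy group is meta to the migrating carbon and gives no assistance, so migration of the methylene carbon is a real competitor, and the peracid also meets the very electron-rich dibenzyloxy ring. A1 needs its own enantioselective synthesis. A2 still lacks C2, C3 and ring B, so lactone reduction, olefination, dihydroxylation and ring closure must follow, with two more stereocentres to be set relative to C4.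
- Comparison: on the C4 centre this alternative is the better one, because the configuration is carried through from an early C–C bond formation instead of resting on face-selective capture of a cation, and no late bromination is needed. Mechanistically its key step is also the safer one (a known rearrangement against a new oxidative ring closure). On step economy it is clearly worse: the chosen plan reaches the brominated upper unit 16 in eleven operations with C3 from the chiral pool, and A2 leaves the lower heterocycle unsolved.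

Alternative 2: Ring C is cut at C3–C4 and O1–C2 together. The benzhydrol A3 would be ionised by a chiral BINOL-derived hydrogen phosphate to the o-quinone methide A4, which adds the (E)-enol acetate A5 in a [4+2] sense to give the 3-O-acetyl upper unit A6 with brominated ring D at C4.
- In favour: two bonds, one ring and three stereocentres are formed in one catalytic step from two simple halves; ring D arrives with its bromine, so neither a Friedel–Crafts coupling nor a late bromination is needed. On bond economy and convergence this alternative is the better one.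
- Against it here: an enol ester has not been shown as the two-carbon partner in this type of catalysis. The regiochemistry relies on the aryl group overriding the polarisation by the acetoxy group. The 3,4-trans relationship depends on one mode of approach, and the enantioselectivity on a hindered diaryl-substituted A4. The acetate must then be exchanged for a silyl ether before the aryllithium chemistry, which adds two steps.
- Comparison: the step count to 16 would be about equal. The chosen plan takes C3 from the chiral pool and sets C2 and C4 by substrate control, at the price of using its one unprecedented reaction type twice. Alternative 2 would add a second, unrelated unprecedented step whose three selectivities all rest on the catalyst. Structurally both arrive at the same upper unit.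

Alternative 3: Ring F is cut at C3L–C4L. SmI2 would couple the ring-D aldehyde carbon with the α-aryloxy aldehyde carbon of the dialdehyde A7 (pinacol coupling) and give the per-silylated target with free 3L,4L-cis-diol, A8.
- In favour: ring F and both carbinol centres are formed at once, and cis-diols are the usual outcome of such chelated ring closures. For the axial 4L-hydroxyl this is the equal or the better of the chosen plan, which needs a separate face-selective reduction. A8 is one deprotection from the target.
- Against it here: C2L in A7 is an α-aryloxy, α-aryl aldehyde centre, which enolises easily and has no chiral-pool origin. α-Oxygenated carbonyl compounds tend to lose the α-substituent under SmI2 before they couple. The 2L,3L-trans relationship depends on substrate control from that labile centre.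
- Comparison: the end game is shorter by two steps and the diol configuration is better founded, but the precursor is longer to make and less stable. The chosen plan has the more secure C2L and C3L (chiral pool plus a closure governed by allylic strain), and the alternative has the more secure C4L.

Key step: step 14

Remarks on the chemistry, before the steps:
- Abbreviations: TBS = tert-butyldimethylsilyl, TBSO = (tert-butyldimethylsilyl)oxy, Bn = benzyl. "4α" means on the face of ring C opposite to O3 (3,4-trans).
- Assumption: (R)-danshensu is used as the free acid; its sodium salt would be benzylated under the same conditions.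
- Structure check: re-derivation gives 2R,3S,4R for the upper and 2R,3S,4S for the lower unit. C3L reads R in the open-chain ketones and in the 4-ketone and S in the diol only because the ranking of its neighbours changes, so (R)-danshensu is the correct enantiomer. The C4 descriptor likewise changes with the ring-D substituents, and the SMILES strings define the configuration. No connectivity had to be corrected.
- Precursor design: O3L is carried through the key step as its TBS ether, not as the free hydroxyl. A free hydroxyl there sits on the carbon β to ring E and could add to the o-quinone in a five-membered closure, and it would open the α-ketol isomerisation channels of precursor and product. As a silyl ether it also removes one later protection and leaves only fast aryl benzyl ether cleavages for the hydrogenolysis. The disconnection and the skeletons of precursor 19 and product 22 are unchanged.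

## Route

Step 1
Reactants: 1 (R)-danshensu, (2R)-3-(3,4-dihydroxyphenyl)-2-hydroxypropanoic acid
Product: 2 benzyl (2R)-3-[3,4-bis(benzyloxy)phenyl]-2-hydroxypropanoate
Conditions: BnBr (3.3 equiv), K2CO3 (3.5 equiv), DMF, 0 → 23 °C, Ar
Reagents that add atoms: benzyl bromide, BrCc1ccccc1
Why: Williamson alkylation of the two phenoxides and of the carboxylate; K2CO3 does not ionise the secondary hydroxyl, which stays free, and the stereocentre is not touched.

Step 2
Reactants: 2 benzyl (2R)-3-[3,4-bis(benzyloxy)phenyl]-2-hydroxypropanoate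
Product: 3 benzyl (2R)-3-[3,4-bis(benzyloxy)phenyl]-2-(TBSO)propanoate
Conditions: TBSCl (1.5 equiv), imidazole (3 equiv), DMF, 23 °C
Reagents that add atoms: tert-butyldimethylsilyl chloride, CC(C)(C)[Si](C)(C)Cl
Why: Imidazole-promoted silylation of the secondary alcohol; this silyl ether later serves as the O3 and O3L protecting group of both flavonoid units.

Step 3
Reactants: 3 benzyl (2R)-3-[3,4-bis(benzyloxy)phenyl]-2-(TBSO)propanoate
Product: 4 (2R)-3-[3,4-bis(benzyloxy)phenyl]-2-(TBSO)-N-methoxy-N-methylpropanamide
Conditions: MeNH(OMe)·HCl (1.6 equiv), i-PrMgCl (3.2 equiv), THF, −20 → 0 °C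
Reagents that add atoms: N,O-dimethylhydroxylamine hydrochloride, CNOC.Cl
Why: Direct aminolysis of the ester by the chloromagnesium amide formed in the flask (Weinreb amide formation); α-silyloxy esters undergo this exchange without epimerisation.

Step 4
Reactants: 5 1,3-bis(benzyloxy)benzene
Product: 6 2,4-bis(benzyloxy)-1-bromobenzene
Conditions: NBS (1.0 equiv), MeCN, 0 °C
Reagents that add atoms: N-bromosuccinimide, O=C1CCC(=O)N1Br
Why: Electrophilic aromatic bromination at the position para to one benzyloxy group and ortho to the other, the most activated unhindered site.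

Step 5
Reactants: 6 2,4-bis(benzyloxy)-1-bromobenzene; 4 (2R)-3-[3,4-bis(benzyloxy)phenyl]-2-(TBSO)-N-methoxy-N-methylpropanamide
Product: 8 (2R)-1-[2,4-bis(benzyloxy)phenyl]-3-[3,4-bis(benzyloxy)phenyl]-2-(TBSO)propan-1-one, via [2,4-bis(benzyloxy)phenyl]lithium 7 (not isolated)
Conditions: n-BuLi (1.05 equiv), THF, −78 °C; then 4 (0.9 equiv), −78 → −40 °C; aq NH4Cl
Reagents that add atoms: none
Why: Bromine–lithium exchange followed by Weinreb ketone synthesis; the chelated tetrahedral intermediate prevents a second addition and keeps the α-centre from enolising.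

Step 6
Reactants: 8 (2R)-1-[2,4-bis(benzyloxy)phenyl]-3-[3,4-bis(benzyloxy)phenyl]-2-(TBSO)propan-1-one
Product: 9 (2R)-2-(TBSO)-1-(2,4-dihydroxyphenyl)-3-(3,4-dihydroxyphenyl)propan-1-one
Conditions: H2 (1 atm), Pd/C (10%), EtOAc–EtOH (4:1), 23 °C; used at once under Ar
Reagents that add atoms: none
Why: Hydrogenolysis of four aryl benzyl ethers; the hydrogen-bonded 2,4-dihydroxyaryl ketone and the silyl ether are inert under neutral conditions.

Step 7
Reactants: 9 (2R)-2-(TBSO)-1-(2,4-dihydroxyphenyl)-3-(3,4-dihydroxyphenyl)propan-1-one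
Product: 12 (2R,3R)-3-(TBSO)-2-(3,4-dihydroxyphenyl)-7-hydroxychroman-4-one, via ring-B o-quinone 10 (not isolated), via ring-B quinone methide 11 (not isolated)
Conditions: graphite-felt anode, Pt cathode, divided cell, 0.1 molar LiClO4, 2,6-lutidine (2.5 equiv), MeCN–CH2Cl2 (4:1), 0 °C, anode held at the catechol wave (about 0.5 volt against Ag/AgCl, fixed beforehand by cyclic voltammetry), 2.0 F/mol; then 23 °C, Ar
Reagents that add atoms: none
Why: Proposed new method: two-electron anodic oxidation of the only catechol gives o-quinone 10, tautomerisation gives the 2-hydroxy-p-quinone methide 11, and the ketone-bonded ortho-hydroxyl adds to C2 in a 6-exo-trig oxa-Michael closure that restores the catechol; C2 is set trans to the C3 silyloxy group because allylic strain holds C3–H in the quinone methide plane and the tethered phenol attacks from the C4 face. The closest known reactions are the oxidation of 4-alkylcatechols to o-quinones that isomerise to quinone methides and are trapped by internal oxygen nucleophiles, and the quinone-methide ring opening and reclosure by which dihydroflavonols equilibrate at C2 with C3 unchanged.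

Step 8
Reactants: 12 (2R,3R)-3-(TBSO)-2-(3,4-dihydroxyphenyl)-7-hydroxychroman-4-one
Product: 13 (2R,3R)-3,7-bis(TBSO)-2-[3,4-bis(TBSO)phenyl]chroman-4-one
Conditions: TBSCl (3.6 equiv), imidazole (7 equiv), DMF, 0 → 23 °C; neutral work-up
Reagents that add atoms: tert-butyldimethylsilyl chloride, CC(C)(C)[Si](C)(C)Cl
Why: Silylation of the three phenols; it removes the nucleophilic and oxidisable sites of rings A and B before the cationic coupling and before the second anodic step.

Step 9
Reactants: 13 (2R,3R)-3,7-bis(TBSO)-2-[3,4-bis(TBSO)phenyl]chroman-4-one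
Product: 14 (2R,3S,4R)-3,7-bis(TBSO)-2-[3,4-bis(TBSO)phenyl]chroman-4-ol
Conditions: LiBH4 (1.5 equiv), THF, −20 → 0 °C; aq NH4Cl at 0 °C
Reagents that add atoms: none
Why: Hydride reduction of the aryl ketone in an aprotic medium that spares the silyl ether para to the carbonyl; axial attack should give mainly the 3,4-trans alcohol, and the C4 epimer is equally usable because C4 is ionised in the next step.

Step 10
Reactants: 14 (2R,3S,4R)-3,7-bis(TBSO)-2-[3,4-bis(TBSO)phenyl]chroman-4-ol; 5 1,3-bis(benzyloxy)benzene
Product: 15 (2R,3S)-4α-[2,4-bis(benzyloxy)phenyl]-3,7-bis(TBSO)-2-[3,4-bis(TBSO)phenyl]chroman (2,3-trans-3,4-trans)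
Conditions: 5 (6 equiv), BF3·OEt2 (1.2 equiv), CH2Cl2, −78 → −40 °C; aq NaHCO3
Reagents that add atoms: none
Why: Friedel–Crafts alkylation of the arene by the 2,4-dioxygenated benzylic C4 cation, the flavan-4-ol condensation of proanthocyanidin chemistry; the arene attacks anti to the bulky 3-silyloxy group and gives the all-equatorial 3,4-trans product through its position para to one and ortho to the other benzyloxy group. The excess of the unbrominated, more nucleophilic arene suppresses attack by ring A of a second molecule.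

Step 11
Reactants: 15 (2R,3S)-4α-[2,4-bis(benzyloxy)phenyl]-3,7-bis(TBSO)-2-[3,4-bis(TBSO)phenyl]chroman
Product: 16 (2R,3S)-4α-[2,4-bis(benzyloxy)-5-bromophenyl]-3,7-bis(TBSO)-2-[3,4-bis(TBSO)phenyl]chroman
Conditions: NBS (1.0 equiv), MeCN–CH2Cl2 (2:1), −20 → 0 °C
Reagents that add atoms: N-bromosuccinimide, O=C1CCC(=O)N1Br
Why: Electrophilic aromatic bromination at C4aL, which is para to one benzyloxy group and ortho to the other on the only dialkoxy ring; the silyloxy rings A and B are less activated and more hindered.

Step 12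
Reactants: 16 (2R,3S)-4α-[2,4-bis(benzyloxy)-5-bromophenyl]-3,7-bis(TBSO)-2-[3,4-bis(TBSO)phenyl]chroman; 4 (2R)-3-[3,4-bis(benzyloxy)phenyl]-2-(TBSO)-N-methoxy-N-methylpropanamide
Product: 18 (2R)-1-{2,4-bis(benzyloxy)-5-[(2R,3S)-3,7-bis(TBSO)-2-[3,4-bis(TBSO)phenyl]chroman-4α-yl]phenyl}-3-[3,4-bis(benzyloxy)phenyl]-2-(TBSO)propan-1-one, via ring-D aryllithium 17 (not isolated)
Conditions: n-BuLi (1.05 equiv), THF, −78 °C; then 4 (1.3 equiv), −78 → −40 °C; aq NH4Cl
Reagents that add atoms: none
Why: Bromine–lithium exchange and Weinreb ketone synthesis as in step 5; aryl silyl ethers and benzyl ethers tolerate the aryllithium at −78 °C, and the chelated intermediate protects the C3L centre.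

Step 13
Reactants: 18 (2R)-1-{2,4-bis(benzyloxy)-5-[(2R,3S)-3,7-bis(TBSO)-2-[3,4-bis(TBSO)phenyl]chroman-4α-yl]phenyl}-3-[3,4-bis(benzyloxy)phenyl]-2-(TBSO)propan-1-one
Product: 19 (2R)-2-(TBSO)-1-{2,4-dihydroxy-5-[(2R,3S)-3,7-bis(TBSO)-2-[3,4-bis(TBSO)phenyl]chroman-4α-yl]phenyl}-3-(3,4-dihydroxyphenyl)propan-1-one
Conditions: H2 (1 atm), Pd/C (10%), EtOAc–EtOH (4:1), 23 °C; used at once under Ar
Reagents that add atoms: none
Why: Hydrogenolysis of the four aryl benzyl ethers frees rings D and E only; all five silyl ethers, the cyclic benzylic ether O1–C2 and the chelated aryl ketone are stable under neutral conditions.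

Step 14
Reactants: 19 (2R)-2-(TBSO)-1-{2,4-dihydroxy-5-[(2R,3S)-3,7-bis(TBSO)-2-[3,4-bis(TBSO)phenyl]chroman-4α-yl]phenyl}-3-(3,4-dihydroxyphenyl)propan-1-one
Product: 22 (2R,3R)-3-(TBSO)-2-(3,4-dihydroxyphenyl)-7-hydroxy-6-[(2R,3S)-3,7-bis(TBSO)-2-[3,4-bis(TBSO)phenyl]chroman-4α-yl]chroman-4-one, via ring-E o-quinone 20 (not isolated), via ring-E quinone methide 21 (not isolated)
Conditions: graphite-felt anode, Pt cathode, divided cell, 0.1 molar LiClO4, 2,6-lutidine (2.5 equiv), MeCN–CH2Cl2 (4:1), 0 °C, anode held at the catechol wave (about 0.5 volt against Ag/AgCl, fixed beforehand by cyclic voltammetry), 2.0 F/mol; then 23 °C, Ar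
Reagents that add atoms: none
Why: Proposed new method: at the carbon anode the only free catechol (ring E) loses two electrons and two protons, taken up by 2,6-lutidine, to give o-quinone 20; the lutidine–lutidinium pair then moves one C2L proton to a quinone oxygen and gives the 2-hydroxy-p-quinone methide 21, whose exocyclic carbon is C2L. The C8aL hydroxyl, held next to C2L by its hydrogen bond to the C4L carbonyl, adds to the methide carbon while ring E returns to the catechol; this forms O1L–C2L and closes ring F in a 6-exo-trig oxa-Michael mode. The closest known chemistry is the oxidation of 4-alkylcatechols to o-quinones that tautomerise to quinone methides and are trapped by internal oxygen nucleophiles, together with the quinone-methide ring opening and reclosure by which 2,3-trans and 2,3-cis dihydroflavonols interconvert at C2 with C3 unchanged; what is new is reaching that quinone methide by oxidation of the open-chain ketone. C2L is the one new stereocentre and is controlled by the danshensu-derived C3L: allylic strain keeps C3L–H in the plane of the quinone methide, the tethered phenol can reach C2L only from the face of C4L, and the aryl group therefore ends trans to the C3L silyloxy group with both equatorial (2R); a cis isomer could be corrected through the same reversible closure on brief warming with a weak base. The oxidation is chemoselective because rings A and B are silylated, ring D is an acyl-resorcinol that should oxidise well above the catechol, and the anode is held at the catechol wave. Over-oxidation of the product catechol is limited by stopping at 2 F/mol and by redox exchange with unreacted 19, which should be the more easily oxidised catechol. The silyl ether on O3L keeps that oxygen from adding to the o-quinone and blocks α-ketol isomerisation, and C3L itself is not involved in any bond change.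

Step 15
Reactants: 22 (2R,3R)-3-(TBSO)-2-(3,4-dihydroxyphenyl)-7-hydroxy-6-[(2R,3S)-3,7-bis(TBSO)-2-[3,4-bis(TBSO)phenyl]chroman-4α-yl]chroman-4-one
Product: 23 (2R,3R)-3,7-bis(TBSO)-2-[3,4-bis(TBSO)phenyl]-6-[(2R,3S)-3,7-bis(TBSO)-2-[3,4-bis(TBSO)phenyl]chroman-4α-yl]chroman-4-one
Conditions: TBSCl (3.6 equiv), imidazole (7 equiv), DMF, 0 → 23 °C; neutral work-up
Reagents that add atoms: tert-butyldimethylsilyl chloride, CC(C)(C)[Si](C)(C)Cl
Why: Silylation of the three phenols; without it the hydride reagent would form a phenoxide para to the C4L carbonyl and deactivate the ketone, and the ring-E catechol would stay exposed.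

Step 16
Reactants: 23 (2R,3R)-3,7-bis(TBSO)-2-[3,4-bis(TBSO)phenyl]-6-[(2R,3S)-3,7-bis(TBSO)-2-[3,4-bis(TBSO)phenyl]chroman-4α-yl]chroman-4-one
Product: 24 (2R,3S,4S)-3,7-bis(TBSO)-2-[3,4-bis(TBSO)phenyl]-6-[(2R,3S)-3,7-bis(TBSO)-2-[3,4-bis(TBSO)phenyl]chroman-4α-yl]chroman-4-ol (2,3-trans-3,4-cis)
Conditions: LiBH(s-Bu)3 (lithium tri-sec-butylborohydride, 1.5 equiv), THF, −78 °C; aq NH4Cl
Reagents that add atoms: none
Why: The bulky borohydride should approach the C4L carbonyl from the equatorial face, away from the pseudo-axial H-2L, and so place the new hydroxyl axial and cis to the equatorial 3L-silyloxy group (4S). This is the steric approach control known from trialkylborohydride reductions of flavan-3-ones and 2-alkoxycyclohexanones.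

Step 17
Reactants: 24 (2R,3S,4S)-3,7-bis(TBSO)-2-[3,4-bis(TBSO)phenyl]-6-[(2R,3S)-3,7-bis(TBSO)-2-[3,4-bis(TBSO)phenyl]chroman-4α-yl]chroman-4-ol
Product: 25 (2R,3S,4R)-2-(3,4-dihydroxyphenyl)-4-[(2R,3S,4S)-2-(3,4-dihydroxyphenyl)-3,4,7-trihydroxychroman-6-yl]chroman-3,7-diol (CNP0280090.4)
Conditions: HF·pyridine, pyridine, THF, 0 → 23 °C, Ar; excess HF quenched with MeOSiMe3, evaporation, chromatography on Sephadex LH-20
Reagents that add atoms: none
Why: Fluoride cleavage of all eight Si–O bonds under pyridine-buffered conditions; the non-aqueous quench avoids both strong acid and base, which spares the benzylic 4L-hydroxyl and the catechols.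

## Compound list

1 | (R)-danshensu, (2R)-3-(3,4-dihydroxyphenyl)-2-hydroxypropanoic acid | OC(=O)[C@H](O)Cc1ccc(O)c(O)c1 | starting material
2 | benzyl (2R)-3-[3,4-bis(benzyloxy)phenyl]-2-hydroxypropanoate | O=C(OCc1ccccc1)[C@H](O)Cc1ccc(OCc2ccccc2)c(OCc2ccccc2)c1 | intermediate
3 | benzyl (2R)-3-[3,4-bis(benzyloxy)phenyl]-2-(TBSO)propanoate | O=C(OCc1ccccc1)[C@H](O[Si](C)(C)C(C)(C)C)Cc1ccc(OCc2ccccc2)c(OCc2ccccc2)c1 | intermediate
4 | (2R)-3-[3,4-bis(benzyloxy)phenyl]-2-(TBSO)-N-methoxy-N-methylpropanamide | CON(C)C(=O)[C@H](O[Si](C)(C)C(C)(C)C)Cc1ccc(OCc2ccccc2)c(OCc2ccccc2)c1 | intermediate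
5 | 1,3-bis(benzyloxy)benzene | c1ccc(COc2cccc(OCc3ccccc3)c2)cc1 | starting material
6 | 2,4-bis(benzyloxy)-1-bromobenzene | Brc1ccc(OCc2ccccc2)cc1OCc1ccccc1 | intermediate
7 | [2,4-bis(benzyloxy)phenyl]lithium | [Li]c1ccc(OCc2ccccc2)cc1OCc1ccccc1 | intermediate
8 | (2R)-1-[2,4-bis(benzyloxy)phenyl]-3-[3,4-bis(benzyloxy)phenyl]-2-(TBSO)propan-1-one | O=C(c1ccc(OCc2ccccc2)cc1OCc1ccccc1)[C@H](O[Si](C)(C)C(C)(C)C)Cc1ccc(OCc2ccccc2)c(OCc2ccccc2)c1 | intermediate
9 | (2R)-2-(TBSO)-1-(2,4-dihydroxyphenyl)-3-(3,4-dihydroxyphenyl)propan-1-one | O=C(c1ccc(O)cc1O)[C@H](O[Si](C)(C)C(C)(C)C)Cc1ccc(O)c(O)c1 | intermediate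
10 | o-quinone of 9: 4-[(2R)-2-(TBSO)-3-(2,4-dihydroxyphenyl)-3-oxopropyl]-1,2-benzoquinone | O=C(c1ccc(O)cc1O)[C@H](O[Si](C)(C)C(C)(C)C)CC1=CC(=O)C(=O)C=C1 | intermediate
11 | quinone methide of 9: 4-[(2R)-2-(TBSO)-3-(2,4-dihydroxyphenyl)-3-oxopropylidene]-2-hydroxycyclohexa-2,5-dien-1-one | O=C(c1ccc(O)cc1O)[C@H](O[Si](C)(C)C(C)(C)C)C=C1C=CC(=O)C(O)=C1 | intermediate
12 | (2R,3R)-3-(TBSO)-2-(3,4-dihydroxyphenyl)-7-hydroxychroman-4-one | Oc1ccc2c(c1)O[C@H](c1ccc(O)c(O)c1)[C@@H](O[Si](C)(C)C(C)(C)C)C2=O | intermediate
13 | (2R,3R)-3,7-bis(TBSO)-2-[3,4-bis(TBSO)phenyl]chroman-4-one | CC(C)(C)[Si](C)(C)Oc1ccc2c(c1)O[C@H](c1ccc(O[Si](C)(C)C(C)(C)C)c(O[Si](C)(C)C(C)(C)C)c1)[C@@H](O[Si](C)(C)C(C)(C)C)C2=O | intermediate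
14 | (2R,3S,4R)-3,7-bis(TBSO)-2-[3,4-bis(TBSO)phenyl]chroman-4-ol | CC(C)(C)[Si](C)(C)Oc1ccc2c(c1)O[C@H](c1ccc(O[Si](C)(C)C(C)(C)C)c(O[Si](C)(C)C(C)(C)C)c1)[C@@H](O[Si](C)(C)C(C)(C)C)[C@@H]2O | intermediate
15 | (2R,3S)-4α-[2,4-bis(benzyloxy)phenyl]-3,7-bis(TBSO)-2-[3,4-bis(TBSO)phenyl]chroman | CC(C)(C)[Si](C)(C)Oc1ccc2c(c1)O[C@H](c1ccc(O[Si](C)(C)C(C)(C)C)c(O[Si](C)(C)C(C)(C)C)c1)[C@@H](O[Si](C)(C)C(C)(C)C)[C@@H]2c1ccc(OCc2ccccc2)cc1OCc1ccccc1 | intermediate
16 | (2R,3S)-4α-[2,4-bis(benzyloxy)-5-bromophenyl]-3,7-bis(TBSO)-2-[3,4-bis(TBSO)phenyl]chroman | CC(C)(C)[Si](C)(C)Oc1ccc2c(c1)O[C@H](c1ccc(O[Si](C)(C)C(C)(C)C)c(O[Si](C)(C)C(C)(C)C)c1)[C@@H](O[Si](C)(C)C(C)(C)C)[C@@H]2c1cc(Br)c(OCc2ccccc2)cc1OCc1ccccc1 | intermediate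
17 | aryllithium of 16 (lithium in place of bromine at C4aL) | CC(C)(C)[Si](C)(C)Oc1ccc2c(c1)O[C@H](c1ccc(O[Si](C)(C)C(C)(C)C)c(O[Si](C)(C)C(C)(C)C)c1)[C@@H](O[Si](C)(C)C(C)(C)C)[C@@H]2c1cc([Li])c(OCc2ccccc2)cc1OCc1ccccc1 | intermediate
18 | (2R)-1-{2,4-bis(benzyloxy)-5-[(2R,3S)-3,7-bis(TBSO)-2-[3,4-bis(TBSO)phenyl]chroman-4α-yl]phenyl}-3-[3,4-bis(benzyloxy)phenyl]-2-(TBSO)propan-1-one | CC(C)(C)[Si](C)(C)Oc1ccc2c(c1)O[C@H](c1ccc(O[Si](C)(C)C(C)(C)C)c(O[Si](C)(C)C(C)(C)C)c1)[C@@H](O[Si](C)(C)C(C)(C)C)[C@@H]2c1cc(C(=O)[C@H](O[Si](C)(C)C(C)(C)C)Cc2ccc(OCc3ccccc3)c(OCc3ccccc3)c2)c(OCc2ccccc2)cc1OCc1ccccc1 | intermediate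
19 | (2R)-2-(TBSO)-1-{2,4-dihydroxy-5-[(2R,3S)-3,7-bis(TBSO)-2-[3,4-bis(TBSO)phenyl]chroman-4α-yl]phenyl}-3-(3,4-dihydroxyphenyl)propan-1-one (precursor of the key step) | CC(C)(C)[Si](C)(C)Oc1ccc2c(c1)O[C@H](c1ccc(O[Si](C)(C)C(C)(C)C)c(O[Si](C)(C)C(C)(C)C)c1)[C@@H](O[Si](C)(C)C(C)(C)C)[C@@H]2c1cc(C(=O)[C@H](O[Si](C)(C)C(C)(C)C)Cc2ccc(O)c(O)c2)c(O)cc1O | intermediate
20 | o-quinone of 19 (ring E as 1,2-benzoquinone) | CC(C)(C)[Si](C)(C)Oc1ccc2c(c1)O[C@H](c1ccc(O[Si](C)(C)C(C)(C)C)c(O[Si](C)(C)C(C)(C)C)c1)[C@@H](O[Si](C)(C)C(C)(C)C)[C@@H]2c1cc(C(=O)[C@H](O[Si](C)(C)C(C)(C)C)CC2=CC(=O)C(=O)C=C2)c(O)cc1O | intermediate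
21 | quinone methide of 19 (ring E as 2-hydroxy-p-quinone methide, methide carbon C2L) | CC(C)(C)[Si](C)(C)Oc1ccc2c(c1)O[C@H](c1ccc(O[Si](C)(C)C(C)(C)C)c(O[Si](C)(C)C(C)(C)C)c1)[C@@H](O[Si](C)(C)C(C)(C)C)[C@@H]2c1cc(C(=O)[C@H](O[Si](C)(C)C(C)(C)C)C=C2C=CC(=O)C(O)=C2)c(O)cc1O | intermediate
22 | (2R,3R)-3-(TBSO)-2-(3,4-dihydroxyphenyl)-7-hydroxy-6-[(2R,3S)-3,7-bis(TBSO)-2-[3,4-bis(TBSO)phenyl]chroman-4α-yl]chroman-4-one (product of the key step) | CC(C)(C)[Si](C)(C)Oc1ccc2c(c1)O[C@H](c1ccc(O[Si](C)(C)C(C)(C)C)c(O[Si](C)(C)C(C)(C)C)c1)[C@@H](O[Si](C)(C)C(C)(C)C)[C@@H]2c1cc2c(cc1O)O[C@H](c1ccc(O)c(O)c1)[C@@H](O[Si](C)(C)C(C)(C)C)C2=O | intermediate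
23 | (2R,3R)-3,7-bis(TBSO)-2-[3,4-bis(TBSO)phenyl]-6-[(2R,3S)-3,7-bis(TBSO)-2-[3,4-bis(TBSO)phenyl]chroman-4α-yl]chroman-4-one | CC(C)(C)[Si](C)(C)Oc1ccc2c(c1)O[C@H](c1ccc(O[Si](C)(C)C(C)(C)C)c(O[Si](C)(C)C(C)(C)C)c1)[C@@H](O[Si](C)(C)C(C)(C)C)[C@@H]2c1cc2c(cc1O[Si](C)(C)C(C)(C)C)O[C@H](c1ccc(O[Si](C)(C)C(C)(C)C)c(O[Si](C)(C)C(C)(C)C)c1)[C@@H](O[Si](C)(C)C(C)(C)C)C2=O | intermediate
24 | (2R,3S,4S)-3,7-bis(TBSO)-2-[3,4-bis(TBSO)phenyl]-6-[(2R,3S)-3,7-bis(TBSO)-2-[3,4-bis(TBSO)phenyl]chroman-4α-yl]chroman-4-ol | CC(C)(C)[Si](C)(C)Oc1ccc2c(c1)O[C@H](c1ccc(O[Si](C)(C)C(C)(C)C)c(O[Si](C)(C)C(C)(C)C)c1)[C@@H](O[Si](C)(C)C(C)(C)C)[C@@H]2c1cc2c(cc1O[Si](C)(C)C(C)(C)C)O[C@H](c1ccc(O[Si](C)(C)C(C)(C)C)c(O[Si](C)(C)C(C)(C)C)c1)[C@@H](O[Si](C)(C)C(C)(C)C)[C@H]2O | intermediate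
25 | (2R,3S,4R)-2-(3,4-dihydroxyphenyl)-4-[(2R,3S,4S)-2-(3,4-dihydroxyphenyl)-3,4,7-trihydroxychroman-6-yl]chroman-3,7-diol | Oc1ccc2c(c1)O[C@H](c1ccc(O)c(O)c1)[C@@H](O)[C@@H]2c1cc2c(cc1O)O[C@H](c1ccc(O)c(O)c1)[C@@H](O)[C@H]2O | target

## Step count and least certain steps

Total: 17 steps. Longest linear sequence: 16 steps (1 to 25 through steps 1–3 and 5–17; step 4 is the only branch, and amide 4 enters twice).

Step 14 (key step, new method). The most likely failure is loss of the C3L proton from quinone methide 21 in competition with ring closure. That proton is α to the ketone and vinylogous to the methide, and its loss would flatten C3L to an enol ether and re-aromatise ring E without forming O1L–C2L. Further risks are re-oxidation of the product catechol once little 19 is left, and slow tautomerisation of 20, which would give intermolecular quinone coupling time to compete.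
Fallback with known chemistry, setting out from 18 and returning at 22: chelation-assisted cleavage with MgBr2·OEt2 removes only the benzyl ether ortho to the ketone and gives the 8aL-phenol F1. DDQ then abstracts hydride from the methylene para to a ring-E benzyloxy group and the phenol captures the benzylic cation (the DDQ cyclodehydrogenation by which 2-(3-arylpropyl)phenols give flavans), giving the tri-O-benzyl dihydroflavonol F2. Hydrogenolysis over Pd/C removes the three benzyl groups and delivers 22. Ring E is never a free catechol on this path, so no quinone is involved.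

Step 7 (new method, same reaction type on the simple substrate). The same processes may intervene: proton loss from C3 of 11 in place of closure, and over-oxidation of the product catechol towards the flavonol level. A failure here would show early that the key step needs its fallback.
Fallback with known chemistry, setting out from 8 and returning at 12: MgBr2·OEt2 cleaves the benzyl ether ortho to the ketone to give the 2'-phenol F3, DDQ cyclodehydrogenation gives the tri-O-benzyl dihydroflavonol F4, and hydrogenolysis over Pd/C gives 12.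

Step 10. Direct ionisation of the 4-hydroxyl by BF3·OEt2 may need warming, because the silyloxy group makes ring A a weaker donor than in benzyl-protected flavans. Loss of the O7 silyl group from the cation, elimination towards C3, and capture of the cation from the face of O3 (3,4-cis isomer) could then compete.
Fallback, setting out from 14 and returning at 15: the alcohol is first converted with Cl3CCN and catalytic DBU into the 4-O-trichloroacetimidate F5. This ionises with catalytic TMSOTf at −78 °C in the presence of 5, so the cation is formed and captured at a temperature at which silyl loss and elimination are slow. The leaving group is then installed in a separate, base-mediated step instead of by stoichiometric Lewis acid on the free alcohol.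

Step 16. Hydride delivery may not be selective enough for the equatorial face, since the neighbouring silyloxy group and the large C6L substituent could change the usual steric bias and give some 3,4-trans alcohol.
Fallback, setting out from 23 and returning at 24: catalyst-controlled Noyori transfer hydrogenation with RuCl[(R,R)-TsDPEN](p-cymene) in HCO2H–Et3N. The chiral catalyst selects the carbonyl face through its interaction with the fused arene and not through steric approach; the (R,R) catalyst is the one that places the hydroxyl on the β face in chroman-4-ones. This fallback makes no new compound (F0).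

Step 17. The liberated benzylic 4L-hydroxyl, para to O7L, may ionise under HF·pyridine while the two hindered secondary silyl ethers are still being cleaved, which would lead to self-condensation.
Fallback, setting out from 22 and returning at 25: all five silyl groups are removed at the robust ketone stage with HF·pyridine to give the free-phenolic dihydroflavonol F6. Its ketone is then reduced by the same (R,R)-configured Ru transfer-hydrogenation catalyst in HCO2H–Et3N, so the sensitive diol is formed in the last operation and never meets fluoride. This also bypasses steps 15 and 16.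

## Further compounds

F1 | step 14 | (2R)-1-{4-(benzyloxy)-2-hydroxy-5-[(2R,3S)-3,7-bis(TBSO)-2-[3,4-bis(TBSO)phenyl]chroman-4α-yl]phenyl}-3-[3,4-bis(benzyloxy)phenyl]-2-(TBSO)propan-1-one | CC(C)(C)[Si](C)(C)Oc1ccc2c(c1)O[C@H](c1ccc(O[Si](C)(C)C(C)(C)C)c(O[Si](C)(C)C(C)(C)C)c1)[C@@H](O[Si](C)(C)C(C)(C)C)[C@@H]2c1cc(C(=O)[C@H](O[Si](C)(C)C(C)(C)C)Cc2ccc(OCc3ccccc3)c(OCc3ccccc3)c2)c(O)cc1OCc1ccccc1
F2 | step 14 | (2R,3R)-7-(benzyloxy)-2-[3,4-bis(benzyloxy)phenyl]-3-(TBSO)-6-[(2R,3S)-3,7-bis(TBSO)-2-[3,4-bis(TBSO)phenyl]chroman-4α-yl]chroman-4-one | CC(C)(C)[Si](C)(C)Oc1ccc2c(c1)O[C@H](c1ccc(O[Si](C)(C)C(C)(C)C)c(O[Si](C)(C)C(C)(C)C)c1)[C@@H](O[Si](C)(C)C(C)(C)C)[C@@H]2c1cc2c(cc1OCc1ccccc1)O[C@H](c1ccc(OCc3ccccc3)c(OCc3ccccc3)c1)[C@@H](O[Si](C)(C)C(C)(C)C)C2=O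
F3 | step 7 | (2R)-1-[4-(benzyloxy)-2-hydroxyphenyl]-3-[3,4-bis(benzyloxy)phenyl]-2-(TBSO)propan-1-one | O=C(c1ccc(OCc2ccccc2)cc1O)[C@H](O[Si](C)(C)C(C)(C)C)Cc1ccc(OCc2ccccc2)c(OCc2ccccc2)c1
F4 | step 7 | (2R,3R)-7-(benzyloxy)-2-[3,4-bis(benzyloxy)phenyl]-3-(TBSO)chroman-4-one | C(Oc1ccc2c(c1)O[C@H](c1ccc(OCc3ccccc3)c(OCc3ccccc3)c1)[C@@H](O[Si](C)(C)C(C)(C)C)C2=O)c1ccccc1
F5 | step 10 | (2R,3R,4R)-3,7-bis(TBSO)-2-[3,4-bis(TBSO)phenyl]chroman-4-yl 2,2,2-trichloroacetimidate | CC(C)(C)[Si](C)(C)Oc1ccc2c(c1)O[C@H](c1ccc(O[Si](C)(C)C(C)(C)C)c(O[Si](C)(C)C(C)(C)C)c1)[C@@H](O[Si](C)(C)C(C)(C)C)[C@@H]2OC(=N)C(Cl)(Cl)Cl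
F0 | step 16 | none | none
F6 | step 17 | (2R,3R)-2-(3,4-dihydroxyphenyl)-3,7-dihydroxy-6-[(2R,3S,4R)-2-(3,4-dihydroxyphenyl)-3,7-dihydroxychroman-4-yl]chroman-4-one | Oc1ccc2c(c1)O[C@H](c1ccc(O)c(O)c1)[C@@H](O)[C@@H]2c1cc2c(cc1O)O[C@H](c1ccc(O)c(O)c1)[C@@H](O)C2=O
A1 | alternative 1 | (3S)-3-[2,4-bis(benzyloxy)-5-bromophenyl]-6-(TBSO)indan-1-one | O=C1C[C@H](c2cc(Br)c(OCc3ccccc3)cc2OCc2ccccc2)c2ccc(O[Si](C)(C)C(C)(C)C)cc21
A2 | alternative 1 | (4S)-4-[2,4-bis(benzyloxy)-5-bromophenyl]-7-(TBSO)-3,4-dihydrocoumarin | O=C1C[C@H](c2cc(Br)c(OCc3ccccc3)cc2OCc2ccccc2)c2ccc(O[Si](C)(C)C(C)(C)C)cc2O1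
A3 | alternative 2 | [2,4-bis(benzyloxy)-5-bromophenyl][2-hydroxy-4-(TBSO)phenyl]methanol (racemic) | OC(c1ccc(O[Si](C)(C)C(C)(C)C)cc1O)c1cc(Br)c(OCc2ccccc2)cc1OCc1ccccc1
A4 | alternative 2 | 6-{[2,4-bis(benzyloxy)-5-bromophenyl]methylidene}-3-(TBSO)cyclohexa-2,4-dien-1-one (o-quinone methide) | O=C1C=C(O[Si](C)(C)C(C)(C)C)C=CC1=Cc1cc(Br)c(OCc2ccccc2)cc1OCc1ccccc1
A5 | alternative 2 | (E)-2-[3,4-bis(TBSO)phenyl]ethenyl acetate | CC(=O)O/C=C/c1ccc(O[Si](C)(C)C(C)(C)C)c(O[Si](C)(C)C(C)(C)C)c1
A6 | alternative 2 | (2R,3S)-4α-[2,4-bis(benzyloxy)-5-bromophenyl]-7-(TBSO)-2-[3,4-bis(TBSO)phenyl]chroman-3-yl acetate | CC(C)(C)[Si](C)(C)Oc1ccc2c(c1)O[C@H](c1ccc(O[Si](C)(C)C(C)(C)C)c(O[Si](C)(C)C(C)(C)C)c1)[C@@H](OC(C)=O)[C@@H]2c1cc(Br)c(OCc2ccccc2)cc1OCc1ccccc1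
A7 | alternative 3 | (2R)-2-[3,4-bis(TBSO)phenyl]-2-{2-formyl-5-(TBSO)-4-[(2R,3S)-3,7-bis(TBSO)-2-[3,4-bis(TBSO)phenyl]chroman-4α-yl]phenoxy}acetaldehyde | CC(C)(C)[Si](C)(C)Oc1ccc2c(c1)O[C@H](c1ccc(O[Si](C)(C)C(C)(C)C)c(O[Si](C)(C)C(C)(C)C)c1)[C@@H](O[Si](C)(C)C(C)(C)C)[C@@H]2c1cc(C=O)c(O[C@H](c2ccc(O[Si](C)(C)C(C)(C)C)c(O[Si](C)(C)C(C)(C)C)c2)C=O)cc1O[Si](C)(C)C(C)(C)C
A8 | alternative 3 | (2R,3S,4S)-7-(TBSO)-2-[3,4-bis(TBSO)phenyl]-6-[(2R,3S)-3,7-bis(TBSO)-2-[3,4-bis(TBSO)phenyl]chroman-4α-yl]chroman-3,4-diol | CC(C)(C)[Si](C)(C)Oc1ccc2c(c1)O[C@H](c1ccc(O[Si](C)(C)C(C)(C)C)c(O[Si](C)(C)C(C)(C)C)c1)[C@@H](O[Si](C)(C)C(C)(C)C)[C@@H]2c1cc2c(cc1O[Si](C)(C)C(C)(C)C)O[C@H](c1ccc(O[Si](C)(C)C(C)(C)C)c(O[Si](C)(C)C(C)(C)C)c1)[C@@H](O)[C@H]2O
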